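**Plan**

- Numbering used for the same atoms throughout: oxolane O1, C2 (aryl), C3 (bears C9H2OH), C4 (bears C7′(=O)Ar), C5H2. Retrosynthesis: remove the benzyl ethers, invert C4 and return C7′/C9 to a cis-fused γ-lactone (C9 carboxyl tied to the C7′ carbinol), then cut O1–C5 and C2–C3 together.
- Enabling feature: C3 is α to C9, which can sit at the carboxyl level, and C5 is an unsubstituted CH2 on O1. C3–C4–C5 is therefore a latent 1,3-zwitterion, i.e. a cyclopropane fused to the lactone ring and doubly activated at C3 (lactone C=O plus a sacrificial CO2Me), and O1=C2 is the aryl aldehyde. Both aryl rings come from the same aldehyde.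
- Forward: aldehyde → vinyl carbinol (C7′) → diazomalonate → cyclopropane-fused lactone (three- and five-membered rings) → MgI2 ring expansion with the aldehyde closes the oxolane → decarboxylation, lactone reduction, C7′ oxidation with C4 epimerisation, hydrogenolysis.
- Stereochemistry: C7′ is set by lipase resolution and directs the cyclopropanation (C4). In the key step C4 fixes C3 (cis ring fusion) and C2 (aryl exo). C7′ is then erased as the ketone and C4 is inverted under thermodynamic control to the all-trans (2S,3R,4S) oxolane.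

Key step: step 6

Remark: 4-(benzyloxy)-3,5-dimethoxybenzaldehyde (1) is taken as the commercial source of both aryl units, and the aryl-exo lactone is assumed to be the major diastereomer of step 5 (the minor one would be removed by chromatography).

**Route**

Step 1
Reactants: 1 4-(benzyloxy)-3,5-dimethoxybenzaldehyde; 2 vinylmagnesium bromide
Product: 3 rac-1-[4-(benzyloxy)-3,5-dimethoxyphenyl]prop-2-en-1-ol
Conditions: THF, −78 to 0 °C; then aq. NH4Cl
Reagents that add atoms: none
Why: Grignard 1,2-addition to the aromatic aldehyde should give the secondary allylic alcohol; the new C7′ centre is formed unselectively and is resolved in step 2.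

Step 2
Reactants: 3 rac-1-[4-(benzyloxy)-3,5-dimethoxyphenyl]prop-2-en-1-ol
Product: 4 (1S)-1-[4-(benzyloxy)-3,5-dimethoxyphenyl]prop-2-en-1-ol
Conditions: immobilised Candida antarctica lipase B, vinyl acetate, MTBE, 30 °C, stopped just past half conversion
Reagents that add atoms: none
Why: Lipase-catalysed kinetic resolution (enantioselective transesterification) should acylate the (R)-alcohol, as for 1-arylethanol-type carbinols with the aryl group as the large substituent, and leave the (S)-alcohol in high enantiomeric purity.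

Step 3
Reactants: 4 (1S)-1-[4-(benzyloxy)-3,5-dimethoxyphenyl]prop-2-en-1-ol; 5 methyl 3-chloro-3-oxopropanoate
Product: 6 (1S)-1-[4-(benzyloxy)-3,5-dimethoxyphenyl]prop-2-en-1-yl methyl propanedioate
Conditions: pyridine, CH2Cl2, 0 °C
Reagents that add atoms: none
Why: O-acylation with the acid chloride under mild base takes place at oxygen only, so the C7′ configuration is retained.

Step 4
Reactants: 6 (1S)-1-[4-(benzyloxy)-3,5-dimethoxyphenyl]prop-2-en-1-yl methyl propanedioate
Product: 7 (1S)-1-[4-(benzyloxy)-3,5-dimethoxyphenyl]prop-2-en-1-yl methyl 2-diazopropanedioate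
Conditions: 4-acetamidobenzenesulfonyl azide, Et3N, MeCN, 0 °C to rt
Reagents that add atoms: 4-acetamidobenzenesulfonyl azide, CC(=O)Nc1ccc(cc1)S(=O)(=O)N=[N+]=[N-]
Why: Regitz diazo transfer to the malonate methylene is standard and leaves the allylic ester stereocentre untouched.

Step 5
Reactants: 7 (1S)-1-[4-(benzyloxy)-3,5-dimethoxyphenyl]prop-2-en-1-yl methyl 2-diazopropanedioate
Product: 8 methyl (1R,4S,5S)-4-[4-(benzyloxy)-3,5-dimethoxyphenyl]-2-oxo-3-oxabicyclo[3.1.0]hexane-1-carboxylate
Conditions: Rh2(esp)2 (1 mol %; esp = α,α,α′,α′-tetramethyl-1,3-benzenedipropanoate), CH2Cl2, slow addition, rt to 40 °C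
Reagents that add atoms: none
Why: Rhodium-carbenoid intramolecular cyclopropanation of an allyl diazomalonate is the standard entry to 3-oxabicyclo[3.1.0]hexan-2-ones, and the C7′ centre should steer the carbenoid to the alkene face that leaves the aryl group exo (anti to the cyclopropane CH2), which sets C4 and C3 of the three-membered ring by substrate control.

Step 6
Reactants: 8 methyl (1R,4S,5S)-4-[4-(benzyloxy)-3,5-dimethoxyphenyl]-2-oxo-3-oxabicyclo[3.1.0]hexane-1-carboxylate; 1 4-(benzyloxy)-3,5-dimethoxybenzaldehyde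
Product: 11 methyl (1S,4S,5R,8R)-4,8-bis[4-(benzyloxy)-3,5-dimethoxyphenyl]-2-oxo-3,7-dioxabicyclo[3.3.0]octane-1-carboxylate, via iodomethyl lactone magnesium enolate 9 (not isolated), via magnesium aldolate 10 (not isolated)
Conditions: MgI2 (1 equiv), 1 (1.5 equiv), THF, 65 °C, sealed tube
Reagents that add atoms: none
Why: Proposed new method: MgI2 chelates the lactone and ester carbonyls on C3 and iodide opens the cyclopropane at the unsubstituted C5 (homo-Michael SN2) to give the chelated enolate 9 with a CH2I arm on C4; reversible aldol addition of 9 to aldehyde 1 forms C3–C2, and the aldolate 10 then displaces iodide at C5 to form O1–C5 and return MgI2. The closest known reaction type is the MgI2-mediated ring expansion of activated cyclopropanes (spiro-cyclopropyl oxindoles, methylenecyclopropane amides) with aldimines and aldehydes, together with the iodide-induced ring-opening aldol of cyclopropyl ketones; the extension is the use of a donor-free, malonate-type cyclopropane-fused lactone with an aromatic aldehyde. The oxolane closes in the 5-exo-tet mode. The retained C4 centre controls the new ones: only the aldolate whose C3–C2 bond is cis to the C4–CH2I arm can cyclise, so the C3/C4 ring fusion must be cis, and C2 places its aryl group on the convex (exo) face, trans to the lactone carbonyl C9. The selectivity needed is iodide attack at C5 and not at C4 or at the benzylic lactone carbon C7′, which the unhindered primary carbon and the strain release should secure; because C3 is quaternary the aldolate cannot dehydrate, so unproductive aldolates revert and funnel to 11.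

Step 7
Reactants: 11 methyl (1S,4S,5R,8R)-4,8-bis[4-(benzyloxy)-3,5-dimethoxyphenyl]-2-oxo-3,7-dioxabicyclo[3.3.0]octane-1-carboxylate
Product: 12 (1S,4S,5R,8S)-4,8-bis[4-(benzyloxy)-3,5-dimethoxyphenyl]-3,7-dioxabicyclo[3.3.0]octan-2-one
Conditions: LiCl, DMSO–H2O, 130 °C
Reagents that add atoms: none
Why: Krapcho dealkoxycarbonylation removes the activating ester, and protonation of the resulting lactone enolate can only give the cis-fused bicycle, which sets C3–H with C9 trans to the C2 aryl group.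

Step 8
Reactants: 12 (1S,4S,5R,8S)-4,8-bis[4-(benzyloxy)-3,5-dimethoxyphenyl]-3,7-dioxabicyclo[3.3.0]octan-2-one
Product: 13 (S)-[4-(benzyloxy)-3,5-dimethoxyphenyl]{(3R,4R,5S)-5-[4-(benzyloxy)-3,5-dimethoxyphenyl]-4-(hydroxymethyl)oxolan-3-yl}methanol
Conditions: LiAlH4, THF, 0 °C to rt
Reagents that add atoms: none
Why: Hydride reduction of the γ-lactone to the 1,4-diol frees C9 as the primary alcohol and C7′ as a benzylic alcohol without touching a stereocentre.

Step 9
Reactants: 13 (S)-[4-(benzyloxy)-3,5-dimethoxyphenyl]{(3R,4R,5S)-5-[4-(benzyloxy)-3,5-dimethoxyphenyl]-4-(hydroxymethyl)oxolan-3-yl}methanol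
Product: 15 [4-(benzyloxy)-3,5-dimethoxyphenyl]{(3S,4R,5S)-5-[4-(benzyloxy)-3,5-dimethoxyphenyl]-4-(hydroxymethyl)oxolan-3-yl}methanone, via cis keto alcohol 14 (not isolated)
Conditions: activated MnO2 (excess), CH2Cl2, rt; filter; then DBU (0.3 equiv), CH2Cl2, rt
Reagents that add atoms: none
Why: Chemoselective MnO2 oxidation of the benzylic secondary alcohol beside the primary alcohol should give the aryl ketone, and DBU-mediated enolisation then epimerises the ketone α-carbon C4 from the cis to the thermodynamically preferred all-trans arrangement, which sets the final C4 configuration.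

Step 10
Reactants: 15 [4-(benzyloxy)-3,5-dimethoxyphenyl]{(3S,4R,5S)-5-[4-(benzyloxy)-3,5-dimethoxyphenyl]-4-(hydroxymethyl)oxolan-3-yl}methanone
Product: 16 (4-hydroxy-3,5-dimethoxyphenyl)[(3S,4R,5S)-5-(4-hydroxy-3,5-dimethoxyphenyl)-4-(hydroxymethyl)oxolan-3-yl]methanone
Conditions: H2 (1 atm), 10 % Pd/C, EtOAc–MeOH, rt
Reagents that add atoms: none
Why: Catalytic hydrogenolysis of the two aryl benzyl ethers under mild conditions should leave the aryl ketone and the benzylic ring ether intact and touches no stereocentre.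

**Compound list**

1 | 4-(benzyloxy)-3,5-dimethoxybenzaldehyde | COc1cc(C=O)cc(OC)c1OCc1ccccc1 | starting material
2 | vinylmagnesium bromide | C=C[Mg]Br | starting material
3 | rac-1-[4-(benzyloxy)-3,5-dimethoxyphenyl]prop-2-en-1-ol | C=CC(O)c1cc(OC)c(OCc2ccccc2)c(OC)c1 | intermediate
4 | (1S)-1-[4-(benzyloxy)-3,5-dimethoxyphenyl]prop-2-en-1-ol | C=C[C@H](O)c1cc(OC)c(OCc2ccccc2)c(OC)c1 | intermediate
5 | methyl 3-chloro-3-oxopropanoate (methyl malonyl chloride) | COC(=O)CC(Cl)=O | starting material
6 | (1S)-1-[4-(benzyloxy)-3,5-dimethoxyphenyl]prop-2-en-1-yl methyl propanedioate | C=C[C@H](OC(=O)CC(=O)OC)c1cc(OC)c(OCc2ccccc2)c(OC)c1 | intermediate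
7 | (1S)-1-[4-(benzyloxy)-3,5-dimethoxyphenyl]prop-2-en-1-yl methyl 2-diazopropanedioate | C=C[C@H](OC(=O)C(=[N+]=[N-])C(=O)OC)c1cc(OC)c(OCc2ccccc2)c(OC)c1 | intermediate
8 | methyl (1R,4S,5S)-4-[4-(benzyloxy)-3,5-dimethoxyphenyl]-2-oxo-3-oxabicyclo[3.1.0]hexane-1-carboxylate (aryl exo, anti to the cyclopropane CH2) | COc1cc(cc(OC)c1OCc1ccccc1)[C@H]2OC(=O)[C@]3(C(=O)OC)C[C@H]23 | intermediate
9 | iodomagnesium enolate of methyl 5-aryl-4-(iodomethyl)-2-oxooxolane-3-carboxylate (aryl and CH2I trans) | COc1cc(cc(OC)c1OCc1ccccc1)[C@H]2OC(O[Mg]I)=C(C(=O)OC)[C@@H]2CI | intermediate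
10 | iodomagnesium aldolate of 9 with aldehyde 1 (new C3–C2 bond cis to the CH2I arm) | COc1cc(cc(OC)c1OCc1ccccc1)[C@H]2OC(=O)[C@](C(=O)OC)([C@@H](c3cc(OC)c(OCc4ccccc4)c(OC)c3)O[Mg]I)[C@@H]2CI | intermediate
11 | methyl (1S,4S,5R,8R)-4,8-bis[4-(benzyloxy)-3,5-dimethoxyphenyl]-2-oxo-3,7-dioxabicyclo[3.3.0]octane-1-carboxylate (cis-fused, both aryl groups exo) | COc1cc(cc(OC)c1OCc1ccccc1)[C@H]2OC(=O)[C@]3(C(=O)OC)[C@@H](c4cc(OC)c(OCc5ccccc5)c(OC)c4)OC[C@H]23 | intermediate
12 | (1S,4S,5R,8S)-4,8-bis[4-(benzyloxy)-3,5-dimethoxyphenyl]-3,7-dioxabicyclo[3.3.0]octan-2-one (cis-fused, both aryl groups exo) | COc1cc(cc(OC)c1OCc1ccccc1)[C@H]2OC(=O)[C@@H]3[C@@H](c4cc(OC)c(OCc5ccccc5)c(OC)c4)OC[C@H]23 | intermediate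
13 | (S)-[4-(benzyloxy)-3,5-dimethoxyphenyl]{(3R,4R,5S)-5-[4-(benzyloxy)-3,5-dimethoxyphenyl]-4-(hydroxymethyl)oxolan-3-yl}methanol | OC[C@@H]1[C@@H](c2cc(OC)c(OCc3ccccc3)c(OC)c2)OC[C@@H]1[C@H](O)c1cc(OC)c(OCc2ccccc2)c(OC)c1 | intermediate
14 | [4-(benzyloxy)-3,5-dimethoxyphenyl]{(3R,4R,5S)-5-[4-(benzyloxy)-3,5-dimethoxyphenyl]-4-(hydroxymethyl)oxolan-3-yl}methanone (3,4-cis; may sit partly as its cyclic hemiketal) | OC[C@@H]1[C@@H](c2cc(OC)c(OCc3ccccc3)c(OC)c2)OC[C@@H]1C(=O)c1cc(OC)c(OCc2ccccc2)c(OC)c1 | intermediate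
15 | [4-(benzyloxy)-3,5-dimethoxyphenyl]{(3S,4R,5S)-5-[4-(benzyloxy)-3,5-dimethoxyphenyl]-4-(hydroxymethyl)oxolan-3-yl}methanone (all-trans) | OC[C@@H]1[C@@H](c2cc(OC)c(OCc3ccccc3)c(OC)c2)OC[C@H]1C(=O)c1cc(OC)c(OCc2ccccc2)c(OC)c1 | intermediate
16 | (4-hydroxy-3,5-dimethoxyphenyl)[(3S,4R,5S)-5-(4-hydroxy-3,5-dimethoxyphenyl)-4-(hydroxymethyl)oxolan-3-yl]methanone | COc1cc(C(=O)[C@@H]2CO[C@H](c3cc(OC)c(O)c(OC)c3)[C@H]2CO)cc(OC)c1O | target

Total step count: 10
Longest linear sequence: 10 steps (from 1 to 16; 1 enters a second time in step 6)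

**Steps most likely to fail**

Step 6 (Proposed new method). The cyclopropane may fail to open, the benzylic lactone carbon may ionise instead, or the aldolate may not close. The fallback uses the known tandem conjugate addition–aldol on a chiral butenolide; it sets out again from aldehyde 1 and comes back at 14.
- Thioacetalisation of 1 (propane-1,3-dithiol, BF3·OEt2, CH2Cl2) gives 2-[4-(benzyloxy)-3,5-dimethoxyphenyl]-1,3-dithiane F1.
- Its lithio derivative (n-BuLi, THF, −78 °C) adds 1,4 to the purchased auxiliary (5R)-5-(l-menthyloxy)furan-2(5H)-one F2, anti to the menthyloxy group. The lactone enolate is trapped by a second equivalent of 1, anti to the new substituent, to give the trans,trans-disubstituted menthyloxy lactone F3 (both carbinol epimers).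
- LiAlH4 reduces the lactone and the acetal carbon to give the dithianyl triol F4, with loss of menthol.
- Catalytic camphorsulfonic acid in CH2Cl2 ionises the benzylic alcohol, and the C5 hydroxyl closes the ring under thermodynamic control (aryl trans to the C3 arm) to give the dithianyl oxolane F5.
- Alkylative hydrolysis (MeI, CaCO3, aq. MeCN) unmasks the ketone as 14, which is epimerised with DBU as in step 9 to 15.

Step 5. The carbenoid may show poor facial selectivity, or may attack the electron-rich aryl ring instead of the alkene. The fallback closes the cyclopropane without a carbenoid, from malonate 6 and back at 8, by the known one-pot halogenation–cycloalkylation of allyl malonates (I2, K2CO3, benzyltriethylammonium chloride, toluene).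
- Iodination gives the (1S)-1-arylprop-2-en-1-yl methyl 2-iodopropanedioate F6.
- Carbocyclisation onto the alkene gives the methyl 5-aryl-4-(iodomethyl)-2-oxooxolane-3-carboxylate F7, with aryl and CH2I trans.
- Intramolecular C-alkylation then gives 8 with the aryl group exo.

Step 7. Hot halide may open the oxolane or the benzylic lactone, or the transient enolate may undergo β-elimination. The fallback, from 11 and back at 12, hydrolyses the methyl ester under near-neutral conditions (Me3SnOH, 1,2-dichloroethane, 80 °C) to the 2-oxo-3,7-dioxabicyclo[3.3.0]octane-1-carboxylic acid F8. This malonic half-acid should lose CO2 on gentle warming in toluene to give 12.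

**Further compounds**

F1 | step 6 | 2-[4-(benzyloxy)-3,5-dimethoxyphenyl]-1,3-dithiane | COc1cc(cc(OC)c1OCc1ccccc1)C1SCCCS1
F2 | step 6 | (5R)-5-{[(1R,2S,5R)-5-methyl-2-(propan-2-yl)cyclohexyl]oxy}furan-2(5H)-one (purchased auxiliary) | O=C1C=C[C@H](O[C@@H]2C[C@H](C)CC[C@H]2C(C)C)O1
F3 | step 6 | 3-{[4-(benzyloxy)-3,5-dimethoxyphenyl](hydroxy)methyl}-4-{2-[4-(benzyloxy)-3,5-dimethoxyphenyl]-1,3-dithian-2-yl}-5-(l-menthyloxy)oxolan-2-one (3,4-trans, 4,5-trans; carbinol epimers) | O=C1O[C@@H](O[C@@H]2C[C@H](C)CC[C@H]2C(C)C)[C@H](C2(SCCCS2)c2cc(OC)c(OCc3ccccc3)c(OC)c2)[C@H]1C(O)c1cc(OC)c(OCc2ccccc2)c(OC)c1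
F4 | step 6 | 1-[4-(benzyloxy)-3,5-dimethoxyphenyl]-2-(hydroxymethyl)-3-{2-[4-(benzyloxy)-3,5-dimethoxyphenyl]-1,3-dithian-2-yl}butane-1,4-diol (carbinol epimers) | OC[C@@H]([C@H](CO)C1(SCCCS1)c1cc(OC)c(OCc2ccccc2)c(OC)c1)C(O)c1cc(OC)c(OCc2ccccc2)c(OC)c1
F5 | step 6 | {2-[4-(benzyloxy)-3,5-dimethoxyphenyl]-4-{2-[4-(benzyloxy)-3,5-dimethoxyphenyl]-1,3-dithian-2-yl}oxolan-3-yl}methanol (2,3-trans, 3,4-cis) | OC[C@@H]1[C@@H](c2cc(OC)c(OCc3ccccc3)c(OC)c2)OC[C@@H]1C1(SCCCS1)c1cc(OC)c(OCc2ccccc2)c(OC)c1
F6 | step 5 | (1S)-1-[4-(benzyloxy)-3,5-dimethoxyphenyl]prop-2-en-1-yl methyl 2-iodopropanedioate | C=C[C@H](OC(=O)C(I)C(=O)OC)c1cc(OC)c(OCc2ccccc2)c(OC)c1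
F7 | step 5 | methyl 5-[4-(benzyloxy)-3,5-dimethoxyphenyl]-4-(iodomethyl)-2-oxooxolane-3-carboxylate (4,5-trans; C3 epimers) | COc1cc(cc(OC)c1OCc1ccccc1)[C@H]2OC(=O)C(C(=O)OC)[C@@H]2CI
F8 | step 7 | 4,8-bis[4-(benzyloxy)-3,5-dimethoxyphenyl]-2-oxo-3,7-dioxabicyclo[3.3.0]octane-1-carboxylic acid (same configuration as 11) | COc1cc(cc(OC)c1OCc1ccccc1)[C@H]2OC(=O)[C@]3(C(O)=O)[C@@H](c4cc(OC)c(OCc5ccccc5)c(OC)c4)OC[C@H]23
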